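(The runs are simulated on assumed constants.)

Do not carry dawn's last J slope forward unchanged: the slope falls, and the reckoning hangs on how fast.

| flask | G | L | remark | time |
|---|---|---|---|---|
| dawn | 0.050 M | 0.045 M | run made earlier |  |
| winter | 0.075 M | 0.045 M | run made earlier |  |
| birch | 0.050 M | 0.0450 M (fed, over 20 min) | all else is in the flask from the start; the feed brings no volume worth counting | 50 min |
| elm | 0.050 M (fed, over 20 min) | 0.0450 M | all else is in the flask from the start; the feed brings no volume worth counting | 50 min |
| maple | 0.050 M | 0.0450 M | everything together at the start | 50 min |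

| run | time / min | J / % | G / % |
|---|---|---|---|
| dawn | 2.50 | 4.0 | 47.7 |
| dawn | 4.00 | 5.5 | 34.1 |
| dawn | 6.00 | 8.3 | 25.5 |
| dawn | 10.0 | 13.7 | 18.6 |
| dawn | 20.0 | 22.6 | 14.0 |
| dawn | 30.0 | 29.5 | 13.0 |
| winter | 0.667 | 0.2 | 79.1 |
| winter | 2.00 | 2.3 | 53.5 |
| winter | 4.00 | 5.3 | 34.5 |
| winter | 5.00 | 6.9 | 29.2 |
| winter | 8.00 | 10.1 | 22.7 |
| winter | 10.0 | 11.1 | 18.8 |

(scatter of a reading: 0.5 percentage points)

1. the flask that comes out highest in amount of J, in percent of the G charged, or "all alike" when all lie within 1.5 percentage points (birch / elm / maple / all alike)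
2. J at the end, in percent of the G charged, birch
3. J at the end, in percent of the G charged, elm
4. J at the end, in percent of the G charged, maple

- percentages count the G that a species holds: one E counts as two
- on the list of suspects stand: L + Z -> J; 2 G -> E; G <-> X; G + L <-> D; G <-> Z

Maple has dawn's charge, so read maple's future from dawn. Between 6.00 min and 10.0 min, J rises by 0.0135 min⁻¹ of the charge; between 20.0 min and 30.0 min, by 0.00690 min⁻¹. From midpoint to midpoint, take the slope half-life, the time in which the J slope halves: 17.6 min.

Bound from above, slope held: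

29.5% + 0.00690 min⁻¹ × 20.0 min = 43.3%

Bound from below, slope halving every 17.6 min:

37.3%

The slope read between 10.0 min and 20.0 min, 0.00890 min⁻¹, puts the late halving slower than 17.6 min, so this is the low side. The bracket is maple's; in birch, L, charged below G, comes in over 20 min, and in elm, G does.

The forecast names maple, with 35% for birch, 35.5% for elm and 41% for maple, and says of the first “For birch, L is short early”. Its maple figure stands inside the bracket.

Birch comes highest: 42.5%, against 38.2% for maple, which lies in the bracket, and 34.7% for elm.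

    L + Z → J (k = 8.00 M⁻¹ min⁻¹)
    2 G → E (k = 0.400 M⁻¹ min⁻¹)
    G ⇌ X (K = 0.920, k = 0.110 min⁻¹)
    G + L ⇌ D (K = 120 M⁻¹, k = 3.40 M⁻¹ min⁻¹)
    G ⇌ Z (K = 1.20, k = 0.0620 min⁻¹)

Carry the half-life past the feed: a slope read between 20 min and 25.0 min is worth 14.4 min of itself up to 50 min. Birch, with J 29.5% at 25.0 min and slope 0.0100 min⁻¹, reckons to 43.9% and stood at 42.5%. Elm, with J 18.5% and slope 0.0100 min⁻¹, reckons to 32.9% and stood at 34.7%.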